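The dihydropyran ring has a feature the plan uses: the quaternary C2 carries O1 and the methylene C3, the pattern of an opened 2,2-disubstituted epoxide, and C4 is benzylic. Cutting C3–C4 and O1–C8a gives a polarity-reversed benzylic C4 nucleophile with bromine on C8a, and an enantiopure epoxide. In one flask the benzyl Grignard reagent opens the epoxide at CH2 (C3–C4) and the freed tertiary alkoxide is arylated at C8a under palladium catalysis (O1–C8a). No bond to C2 is touched, so the configuration of (S)-2-methylglycidol passes into the ring. The C40 chain, its carbinol set by Sharpless epoxidation, is joined afterwards by two sulfone alkylations and an alkyne allylation.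

Key step: step 7

Remark: read from the structure, both stereocentres are S (chroman C2 and side-chain carbinol C24'; chroman numbering O1–C8a, side chain C1'–C33'); descriptors of intermediates change only where CIP priorities change, never the spatial arrangement. (S)-2-Methylglycidol, (2E,6E)-farnesol, (2E,6E)-farnesyl bromide and geranyl bromide are taken as commercial.

Step 1
Reactants: 1 2,3-dimethylphenol
Product: 2 (2,3-dimethylphenoxy)tri(propan-2-yl)silane
Conditions: TIPSCl, imidazole, DMF, rt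
Reagents that add atoms: chlorotri(propan-2-yl)silane, CC(C)[Si](Cl)(C(C)C)C(C)C
Why: O-silylation of the phenol; the bulky silyl ether should survive the organometallic, basic and hydride steps and later shields its ortho position.

Step 2
Reactants: 2 (2,3-dimethylphenoxy)tri(propan-2-yl)silane
Product: 3 2-{3,4-dimethyl-5-[tri(propan-2-yl)silyloxy]phenyl}-4,4,5,5-tetramethyl-1,3,2-dioxaborolane
Conditions: B2pin2 (1.0 equiv), [Ir(OMe)(cod)]2 (1.5 mol %), 4,4'-di-tert-butyl-2,2'-bipyridine (3 mol %), THF, 80 °C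
Reagents that add atoms: bis(pinacolato)diboron, CC1(C)OB(OC1(C)C)B1OC(C)(C)C(C)(C)O1
Why: Iridium-catalysed C–H borylation is sterically controlled and should take the only ring C–H without an ortho substituent, meta to both the silyloxy and the methyl group.

Step 3
Reactants: 3 2-{3,4-dimethyl-5-[tri(propan-2-yl)silyloxy]phenyl}-4,4,5,5-tetramethyl-1,3,2-dioxaborolane
Product: 5 {3,4-dimethyl-5-[tri(propan-2-yl)silyloxy]phenyl}methanol, via benzylic pinacol boronate 4 (not isolated)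
Conditions: BrCH2Cl, n-BuLi, THF, −78 °C → rt; then H2O2 (30 %), aq NaOH, 0 °C
Reagents that add atoms: bromochloromethane, ClCBr; hydrogen peroxide, OO
Why: Matteson homologation (1,2-aryl shift in the chloromethyl boronate complex) inserts the future C4, and oxidation of the benzylic C–B bond gives the alcohol.

Step 4
Reactants: 5 {3,4-dimethyl-5-[tri(propan-2-yl)silyloxy]phenyl}methanol
Product: 6 {2-bromo-3,4-dimethyl-5-[tri(propan-2-yl)silyloxy]phenyl}methanol
Conditions: NBS, MeCN, 0 °C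
Reagents that add atoms: N-bromosuccinimide, O=C1CCC(=O)N1Br
Why: Electrophilic aromatic bromination should go para to the silyloxy group because the ortho position is shielded by the silyl group; this places bromine on the future C8a.

Step 5
Reactants: 6 {2-bromo-3,4-dimethyl-5-[tri(propan-2-yl)silyloxy]phenyl}methanol
Product: 7 [4-bromo-5-(bromomethyl)-2,3-dimethylphenoxy]tri(propan-2-yl)silane
Conditions: CBr4, PPh3, CH2Cl2, 0 °C
Reagents that add atoms: tetrabromomethane, BrC(Br)(Br)Br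
Why: Appel reaction converts the benzylic alcohol to the bromide under neutral conditions that leave the aryl silyl ether intact.

Step 6
Reactants: 8 (S)-2-methylglycidol [(2S)-2-methyloxiran-2-yl]methanol
Product: 9 (2R)-2-[(benzyloxy)methyl]-2-methyloxirane
Conditions: NaH, BnBr, Bu4NI (cat.), THF, 0 °C → rt
Reagents that add atoms: benzyl bromide, BrCc1ccccc1
Why: Williamson etherification protects the primary alcohol; Payne rearrangement at the quaternary epoxide carbon is slow at 0 °C, so the stereocentre of commercial 8 is kept (the descriptor changes by priority only).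

Step 7
Reactants: 7 [4-bromo-5-(bromomethyl)-2,3-dimethylphenoxy]tri(propan-2-yl)silane, 9 (2R)-2-[(benzyloxy)methyl]-2-methyloxirane
Product: 12 {[(2R)-2-[(benzyloxy)methyl]-2,7,8-trimethyl-3,4-dihydro-2H-chromen-6-yl]oxy}tri(propan-2-yl)silane, via benzylmagnesium bromide 10 (not isolated), via bromomagnesium alkoxide 11 (not isolated)
Conditions: Mg, Et2O, 0 °C (decant); then 9 (1.1 equiv), CuI (10 mol %), THF, −30 → 0 °C; then NaOt-Bu, Pd(OAc)2 (5 mol %), 2-(di-tert-butylphosphino)-1,1'-binaphthyl (6 mol %), toluene, 80 °C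
Reagents that add atoms: none
Why: Magnesium inserts into the benzylic C–Br bond of 7 much faster than into the flanked aryl C–Br bond, and the benzyl Grignard 10, a C4 carbanion equivalent (polarity reversal of a benzylic centre that is normally electrophilic), opens epoxide 9 under copper catalysis by SN2 attack at the unsubstituted CH2, which forms C3–C4 and releases alkoxide 11. After cation exchange with NaOt-Bu, oxidative addition of zerovalent palladium into the aryl C–Br bond, binding of the alkoxide and C–O reductive elimination form O1–C8a. The closest known reactions are the copper-catalysed opening of 2,2-disubstituted epoxides by Grignard reagents and the palladium-catalysed intramolecular etherification of tertiary alcohols with aryl bromides to 2,2-disubstituted chromans, here run in one flask. The dihydropyran ring closes at O1–C8a by reductive elimination from a seven-membered aryl(alkoxo)palladium chelate, that is, a six-membered ring closure by ipso substitution on the arene. No new stereocentre is formed: C2 comes from 9 with none of its bonds broken, so its configuration is that of (S)-2-methylglycidol. The step needs attack at C3 only (secured by the quaternary C2 and low temperature, which also limits Lewis-acid rearrangement of the epoxide) and clean C–O elimination (the tertiary alkoxide has no hydrogen for β-hydride elimination and the two ortho groups on C8a speed reductive elimination).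

Step 8
Reactants: 12 {[(2R)-2-[(benzyloxy)methyl]-2,7,8-trimethyl-3,4-dihydro-2H-chromen-6-yl]oxy}tri(propan-2-yl)silane
Product: 13 [(2R)-2,7,8-trimethyl-6-{[tri(propan-2-yl)silyl]oxy}-3,4-dihydro-2H-chromen-2-yl]methanol
Conditions: H2 (1 atm), Pd/C (10 %), EtOAc, rt
Reagents that add atoms: none
Why: Hydrogenolysis of the benzyl ether; the aryl silyl ether and the chroman are inert and no alkene is present yet.

Step 9
Reactants: 13 [(2R)-2,7,8-trimethyl-6-{[tri(propan-2-yl)silyl]oxy}-3,4-dihydro-2H-chromen-2-yl]methanol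
Product: 14 [(2R)-2,7,8-trimethyl-6-{[tri(propan-2-yl)silyl]oxy}-3,4-dihydro-2H-chromen-2-yl]methyl trifluoromethanesulfonate
Conditions: Tf2O, pyridine, CH2Cl2, −78 → 0 °C
Reagents that add atoms: trifluoromethanesulfonic anhydride, O=S(=O)(OS(=O)(=O)C(F)(F)F)C(F)(F)F
Why: O-sulfonylation gives the triflate, a leaving group reactive enough for substitution at this neopentyl-type carbon next to the quaternary C2.

Step 10
Reactants: 15 (2E,6E)-1-bromo-3,7,11-trimethyldodeca-2,6,10-triene (farnesyl bromide)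
Product: 16 1-methyl-4-{[(2E,6E)-3,7,11-trimethyldodeca-2,6,10-trien-1-yl]sulfonyl}benzene
Conditions: sodium 4-methylbenzenesulfinate, DMF, rt
Reagents that add atoms: sodium 4-methylbenzenesulfinate, Cc1ccc(cc1)S(=O)[O-].[Na+]
Why: S-alkylation of the sulfinate (SN2 at the primary allylic bromide) gives the allylic sulfone with the E alkenes untouched.

Step 11
Reactants: 16 1-methyl-4-{[(2E,6E)-3,7,11-trimethyldodeca-2,6,10-trien-1-yl]sulfonyl}benzene, 14 [(2R)-2,7,8-trimethyl-6-{[tri(propan-2-yl)silyl]oxy}-3,4-dihydro-2H-chromen-2-yl]methyl trifluoromethanesulfonate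
Product: 18 {[(2R)-2,7,8-trimethyl-2-[(3E,7E)-4,8,12-trimethyl-2-(4-methylbenzenesulfonyl)trideca-3,7,11-trien-1-yl]-3,4-dihydro-2H-chromen-6-yl]oxy}tri(propan-2-yl)silane (epimers at C2'), via lithiated sulfone 17 (not isolated)
Conditions: n-BuLi, THF/HMPA, −78 °C; then 14, −78 °C → rt
Reagents that add atoms: none
Why: Alkylation of the α-sulfonyl allyl anion by the primary triflate (sulfone coupling of the Biellmann type) forms C1'–C2'; the sulfonyl-bearing carbon is a transient stereocentre formed without control and removed in step 22.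

Step 12
Reactants: 18 {[(2R)-2,7,8-trimethyl-2-[(3E,7E)-4,8,12-trimethyl-2-(4-methylbenzenesulfonyl)trideca-3,7,11-trien-1-yl]-3,4-dihydro-2H-chromen-6-yl]oxy}tri(propan-2-yl)silane
Product: 19 (2E,6E,10E)-2,6,10-trimethyl-12-(4-methylbenzenesulfonyl)-13-[(2R)-2,7,8-trimethyl-6-{[tri(propan-2-yl)silyl]oxy}-3,4-dihydro-2H-chromen-2-yl]trideca-2,6,10-trien-1-ol
Conditions: SeO2 (20 mol %), t-BuOOH, salicylic acid (10 mol %), CH2Cl2, 0 °C → rt, stopped at partial conversion
Reagents that add atoms: tert-butyl hydroperoxide, CC(C)(C)OO (oxygen relayed by the catalyst SeO2, O=[Se]=O)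
Why: Catalytic SeO2 allylic oxidation (ene reaction, then [2,3]-sigmatropic shift) should prefer the E methyl of the terminal, most electron-rich trisubstituted alkene; the alkene next to the sulfone is deactivated.

Step 13
Reactants: 19 (2E,6E,10E)-2,6,10-trimethyl-12-(4-methylbenzenesulfonyl)-13-[(2R)-2,7,8-trimethyl-6-{[tri(propan-2-yl)silyl]oxy}-3,4-dihydro-2H-chromen-2-yl]trideca-2,6,10-trien-1-ol
Product: 20 {[(2R)-2-[(3E,7E,11E)-13-bromo-4,8,12-trimethyl-2-(4-methylbenzenesulfonyl)trideca-3,7,11-trien-1-yl]-2,7,8-trimethyl-3,4-dihydro-2H-chromen-6-yl]oxy}tri(propan-2-yl)silane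
Conditions: CBr4, PPh3, CH2Cl2, −20 → 0 °C
Reagents that add atoms: tetrabromomethane, BrC(Br)(Br)Br
Why: Appel bromination of the primary allylic alcohol proceeds by SN2 without allylic transposition, so the E geometry is kept.

Step 14
Reactants: 21 (2E,6E)-3,7,11-trimethyldodeca-2,6,10-trien-1-ol (farnesol)
Product: 22 {(2S,3S)-3-[(3E)-4,8-dimethylnona-3,7-dien-1-yl]-3-methyloxiran-2-yl}methanol
Conditions: Ti(Oi-Pr)4 (5 mol %), L-(+)-diethyl tartrate (6 mol %), t-BuOOH, 4 Å MS, CH2Cl2, −20 °C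
Reagents that add atoms: tert-butyl hydroperoxide, CC(C)(C)OO
Why: Sharpless asymmetric epoxidation acts only on the allylic alcohol alkene, and the L-(+)-tartrate ligand directs oxygen to the face that gives the (2S,3S)-epoxide, which sets the future carbinol centre C24'.

Step 15
Reactants: 22 {(2S,3S)-3-[(3E)-4,8-dimethylnona-3,7-dien-1-yl]-3-methyloxiran-2-yl}methanol
Product: 23 (2R,3S)-2-(chloromethyl)-3-[(3E)-4,8-dimethylnona-3,7-dien-1-yl]-3-methyloxirane
Conditions: PPh3, CCl4, NaHCO3, reflux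
Reagents that add atoms: tetrachloromethane, ClC(Cl)(Cl)Cl
Why: Appel chlorination of the primary alcohol under buffered conditions leaves the epoxide untouched (the C2 descriptor changes by priority only).

Step 16
Reactants: 23 (2R,3S)-2-(chloromethyl)-3-[(3E)-4,8-dimethylnona-3,7-dien-1-yl]-3-methyloxirane
Product: 25 (3S,6E)-3,7,11-trimethyldodeca-6,10-dien-1-yn-3-ol, via lithium chloroalkenyl alkoxide 24 (not isolated)
Conditions: n-BuLi (3.2 equiv), THF, −40 °C; aq NH4Cl
Reagents that add atoms: none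
Why: Base-induced double elimination of a 2,3-epoxy chloride (α-deprotonation with epoxide opening, then loss of HCl) gives the terminal propargylic alcohol; the C–O bond at the stereocentre is never broken.

Step 17
Reactants: 26 (2E)-1-bromo-3,7-dimethylocta-2,6-diene (geranyl bromide)
Product: 27 1-{[(2E)-3,7-dimethylocta-2,6-dien-1-yl]sulfonyl}-4-methylbenzene
Conditions: sodium 4-methylbenzenesulfinate, DMF, rt
Reagents that add atoms: sodium 4-methylbenzenesulfinate, Cc1ccc(cc1)S(=O)[O-].[Na+]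
Why: S-alkylation of the sulfinate by SN2 at the primary allylic bromide, as in step 10.

Step 18
Reactants: 27 1-{[(2E)-3,7-dimethylocta-2,6-dien-1-yl]sulfonyl}-4-methylbenzene
Product: 28 (2E,6E)-2,6-dimethyl-8-(4-methylbenzenesulfonyl)octa-2,6-dien-1-ol
Conditions: SeO2 (20 mol %), t-BuOOH, salicylic acid (10 mol %), CH2Cl2, 0 °C → rt
Reagents that add atoms: tert-butyl hydroperoxide, CC(C)(C)OO (oxygen relayed by the catalyst SeO2, O=[Se]=O)
Why: SeO2 allylic oxidation takes the E methyl of the terminal alkene; the alkene next to the sulfone is deactivated.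

Step 19
Reactants: 28 (2E,6E)-2,6-dimethyl-8-(4-methylbenzenesulfonyl)octa-2,6-dien-1-ol
Product: 29 1-{[(2E,6E)-8-bromo-3,7-dimethylocta-2,6-dien-1-yl]sulfonyl}-4-methylbenzene
Conditions: CBr4, PPh3, CH2Cl2, −20 → 0 °C
Reagents that add atoms: tetrabromomethane, BrC(Br)(Br)Br
Why: Appel bromination of the primary allylic alcohol with retention of the E geometry.

Step 20
Reactants: 25 (3S,6E)-3,7,11-trimethyldodeca-6,10-dien-1-yn-3-ol, 29 1-{[(2E,6E)-8-bromo-3,7-dimethylocta-2,6-dien-1-yl]sulfonyl}-4-methylbenzene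
Product: 30 (2E,6E,11S,14E)-3,7,11,15,19-pentamethyl-1-(4-methylbenzenesulfonyl)icosa-2,6,14,18-tetraen-9-yn-11-ol
Conditions: CuI (20 mol %), NaI (20 mol %), K2CO3, DMF, rt
Reagents that add atoms: none
Why: Copper-catalysed allylation of the terminal alkyne (copper acetylide, SN2 at the primary allylic CH2) forms C21'–C22' as a skipped enyne with the E alkene retained; carbonate does not deprotonate the sulfone.

Step 21
Reactants: 30 (2E,6E,11S,14E)-3,7,11,15,19-pentamethyl-1-(4-methylbenzenesulfonyl)icosa-2,6,14,18-tetraen-9-yn-11-ol, 20 {[(2R)-2-[(3E,7E,11E)-13-bromo-4,8,12-trimethyl-2-(4-methylbenzenesulfonyl)trideca-3,7,11-trien-1-yl]-2,7,8-trimethyl-3,4-dihydro-2H-chromen-6-yl]oxy}tri(propan-2-yl)silane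
Product: 32 {[(2R)-2-[(3E,7E,11E,15E,19E,24S,27E)-24-hydroxy-4,8,12,16,20,24,28,32-octamethyl-2,14-bis(4-methylbenzenesulfonyl)tritriaconta-3,7,11,15,19,27,31-heptaen-22-yn-1-yl]-2,7,8-trimethyl-3,4-dihydro-2H-chromen-6-yl]oxy}tri(propan-2-yl)silane (diastereomers at C2' and C14'), via dilithiated sulfone 31 (not isolated)
Conditions: n-BuLi (2.1 equiv), THF/HMPA, −78 °C; then 20, −78 → −20 °C
Reagents that add atoms: none
Why: Second sulfone alkylation: the primary α-sulfonyl carbanion of the alkoxide–carbanion dianion attacks the allylic bromide to form C13'–C14', while the hindered, less acidic α-sulfonyl C–H of 20 stays untouched.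

Step 22
Reactants: 32 the bis-sulfone named in step 21
Product: 33 {[(2S)-2-[(3E,7E,11E,15E,19E,24S,27E)-24-hydroxy-4,8,12,16,20,24,28,32-octamethyltritriaconta-3,7,11,15,19,27,31-heptaen-22-yn-1-yl]-2,7,8-trimethyl-3,4-dihydro-2H-chromen-6-yl]oxy}tri(propan-2-yl)silane
Conditions: PdCl2(dppp) (10 mol %), LiBHEt3, THF, 0 °C → rt
Reagents that add atoms: none
Why: Palladium-catalysed reductive desulfonylation (ionisation to a π-allyl palladium complex, hydride delivery to the less substituted terminus) removes both sulfonyl groups and should leave each trisubstituted E alkene in place.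

Step 23
Reactants: 33 the enyne named in step 22
Product: 34 {[(2S)-2-[(3E,7E,11E,15E,19E,22E,24S,27E)-24-hydroxy-4,8,12,16,20,24,28,32-octamethyltritriaconta-3,7,11,15,19,22,27,31-octaen-1-yl]-2,7,8-trimethyl-3,4-dihydro-2H-chromen-6-yl]oxy}tri(propan-2-yl)silane
Conditions: NaAlH2(OCH2CH2OMe)2, THF, 0 °C → rt
Reagents that add atoms: none
Why: Hydroxyl-directed trans-hydroalumination of the propargylic alcohol, then protonolysis, gives the E allylic alcohol; isolated alkenes do not react.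

Step 24
Reactants: 34 the silyl ether named in step 23
Product: 35 (2S)-2-[(3E,7E,11E,15E,19E,22E,24S,27E)-24-hydroxy-4,8,12,16,20,24,28,32-octamethyltritriaconta-3,7,11,15,19,22,27,31-octaen-1-yl]-2,7,8-trimethyl-3,4-dihydro-2H-chromen-6-ol (target)
Conditions: Bu4NF, AcOH, THF, 0 °C, under argon
Reagents that add atoms: none
Why: Fluoride cleaves the aryl silyl ether under buffered conditions that spare the tertiary allylic alcohol and the polyene.

Compound list

1 | 2,3-dimethylphenol | Cc1cccc(O)c1C | starting material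
2 | (2,3-dimethylphenoxy)tri(propan-2-yl)silane | Cc1cccc(O[Si](C(C)C)(C(C)C)C(C)C)c1C | intermediate
3 | 2-{3,4-dimethyl-5-[tri(propan-2-yl)silyloxy]phenyl}-4,4,5,5-tetramethyl-1,3,2-dioxaborolane | Cc1cc(B2OC(C)(C)C(C)(C)O2)cc(O[Si](C(C)C)(C(C)C)C(C)C)c1C | intermediate
4 | 2-{3,4-dimethyl-5-[tri(propan-2-yl)silyloxy]benzyl}-4,4,5,5-tetramethyl-1,3,2-dioxaborolane (not isolated) | Cc1cc(CB2OC(C)(C)C(C)(C)O2)cc(O[Si](C(C)C)(C(C)C)C(C)C)c1C | intermediate
5 | {3,4-dimethyl-5-[tri(propan-2-yl)silyloxy]phenyl}methanol | Cc1cc(CO)cc(O[Si](C(C)C)(C(C)C)C(C)C)c1C | intermediate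
6 | {2-bromo-3,4-dimethyl-5-[tri(propan-2-yl)silyloxy]phenyl}methanol | OCc1cc(O[Si](C(C)C)(C(C)C)C(C)C)c(C)c(C)c1Br | intermediate
7 | [4-bromo-5-(bromomethyl)-2,3-dimethylphenoxy]tri(propan-2-yl)silane | BrCc1cc(O[Si](C(C)C)(C(C)C)C(C)C)c(C)c(C)c1Br | intermediate
8 | (S)-2-methylglycidol, [(2S)-2-methyloxiran-2-yl]methanol | OC[C@@]1(C)CO1 | starting material
9 | (2R)-2-[(benzyloxy)methyl]-2-methyloxirane | c1ccccc1COC[C@@]2(C)CO2 | intermediate
10 | {2-bromo-3,4-dimethyl-5-[tri(propan-2-yl)silyloxy]benzyl}magnesium bromide (not isolated) | Br[Mg]Cc1cc(O[Si](C(C)C)(C(C)C)C(C)C)c(C)c(C)c1Br | intermediate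
11 | bromomagnesium (2R)-1-(benzyloxy)-4-{2-bromo-3,4-dimethyl-5-[tri(propan-2-yl)silyloxy]phenyl}-2-methylbutan-2-olate (not isolated) | c1ccccc1COC[C@@](O[Mg]Br)(C)CCc2cc(O[Si](C(C)C)(C(C)C)C(C)C)c(C)c(C)c2Br | intermediate
12 | {[(2R)-2-[(benzyloxy)methyl]-2,7,8-trimethyl-3,4-dihydro-2H-chromen-6-yl]oxy}tri(propan-2-yl)silane | c1ccccc1COC[C@@]2(C)CCc3cc(O[Si](C(C)C)(C(C)C)C(C)C)c(C)c(C)c3O2 | intermediate
13 | [(2R)-2,7,8-trimethyl-6-{[tri(propan-2-yl)silyl]oxy}-3,4-dihydro-2H-chromen-2-yl]methanol | OC[C@@]1(C)CCc2cc(O[Si](C(C)C)(C(C)C)C(C)C)c(C)c(C)c2O1 | intermediate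
14 | [(2R)-2,7,8-trimethyl-6-{[tri(propan-2-yl)silyl]oxy}-3,4-dihydro-2H-chromen-2-yl]methyl trifluoromethanesulfonate | FC(F)(F)S(=O)(=O)OC[C@@]1(C)CCc2cc(O[Si](C(C)C)(C(C)C)C(C)C)c(C)c(C)c2O1 | intermediate
15 | (2E,6E)-1-bromo-3,7,11-trimethyldodeca-2,6,10-triene (farnesyl bromide) | CC(C)=CCC/C(C)=C/CC/C(C)=C/CBr | starting material
16 | 1-methyl-4-{[(2E,6E)-3,7,11-trimethyldodeca-2,6,10-trien-1-yl]sulfonyl}benzene | CC(C)=CCC/C(C)=C/CC/C(C)=C/CS(=O)(=O)c1ccc(C)cc1 | intermediate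
17 | α-lithio derivative of 16 (not isolated) | CC(C)=CCC/C(C)=C/CC/C(C)=C/C([Li])S(=O)(=O)c1ccc(C)cc1 | intermediate
18 | {[(2R)-2,7,8-trimethyl-2-[(3E,7E)-4,8,12-trimethyl-2-(4-methylbenzenesulfonyl)trideca-3,7,11-trien-1-yl]-3,4-dihydro-2H-chromen-6-yl]oxy}tri(propan-2-yl)silane, epimers at C2' | CC(C)=CCC/C(C)=C/CC/C(C)=C/C(C[C@@]1(C)CCc2cc(O[Si](C(C)C)(C(C)C)C(C)C)c(C)c(C)c2O1)S(=O)(=O)c1ccc(C)cc1 | intermediate
19 | (2E,6E,10E)-2,6,10-trimethyl-12-(4-methylbenzenesulfonyl)-13-[(2R)-2,7,8-trimethyl-6-{[tri(propan-2-yl)silyl]oxy}-3,4-dihydro-2H-chromen-2-yl]trideca-2,6,10-trien-1-ol | OC/C(C)=C/CC/C(C)=C/CC/C(C)=C/C(C[C@@]1(C)CCc2cc(O[Si](C(C)C)(C(C)C)C(C)C)c(C)c(C)c2O1)S(=O)(=O)c1ccc(C)cc1 | intermediate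
20 | {[(2R)-2-[(3E,7E,11E)-13-bromo-4,8,12-trimethyl-2-(4-methylbenzenesulfonyl)trideca-3,7,11-trien-1-yl]-2,7,8-trimethyl-3,4-dihydro-2H-chromen-6-yl]oxy}tri(propan-2-yl)silane | BrC/C(C)=C/CC/C(C)=C/CC/C(C)=C/C(C[C@@]1(C)CCc2cc(O[Si](C(C)C)(C(C)C)C(C)C)c(C)c(C)c2O1)S(=O)(=O)c1ccc(C)cc1 | intermediate
21 | (2E,6E)-3,7,11-trimethyldodeca-2,6,10-trien-1-ol (farnesol) | CC(C)=CCC/C(C)=C/CC/C(C)=C/CO | starting material
22 | {(2S,3S)-3-[(3E)-4,8-dimethylnona-3,7-dien-1-yl]-3-methyloxiran-2-yl}methanol | CC(C)=CCC/C(C)=C/CC[C@]1(C)O[C@H]1CO | intermediate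
23 | (2R,3S)-2-(chloromethyl)-3-[(3E)-4,8-dimethylnona-3,7-dien-1-yl]-3-methyloxirane | CC(C)=CCC/C(C)=C/CC[C@]1(C)O[C@H]1CCl | intermediate
24 | lithium (3S,6E)-1-chloro-3,7,11-trimethyldodeca-1,6,10-trien-3-olate (not isolated) | CC(C)=CCC/C(C)=C/CC[C@](C)(O[Li])C=CCl | intermediate
25 | (3S,6E)-3,7,11-trimethyldodeca-6,10-dien-1-yn-3-ol | CC(C)=CCC/C(C)=C/CC[C@](C)(O)C#C | intermediate
26 | (2E)-1-bromo-3,7-dimethylocta-2,6-diene (geranyl bromide) | CC(C)=CCC/C(C)=C/CBr | starting material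
27 | 1-{[(2E)-3,7-dimethylocta-2,6-dien-1-yl]sulfonyl}-4-methylbenzene | CC(C)=CCC/C(C)=C/CS(=O)(=O)c1ccc(C)cc1 | intermediate
28 | (2E,6E)-2,6-dimethyl-8-(4-methylbenzenesulfonyl)octa-2,6-dien-1-ol | OC/C(C)=C/CC/C(C)=C/CS(=O)(=O)c1ccc(C)cc1 | intermediate
29 | 1-{[(2E,6E)-8-bromo-3,7-dimethylocta-2,6-dien-1-yl]sulfonyl}-4-methylbenzene | BrC/C(C)=C/CC/C(C)=C/CS(=O)(=O)c1ccc(C)cc1 | intermediate
30 | (2E,6E,11S,14E)-3,7,11,15,19-pentamethyl-1-(4-methylbenzenesulfonyl)icosa-2,6,14,18-tetraen-9-yn-11-ol | CC(C)=CCC/C(C)=C/CC[C@](C)(O)C#CC/C(C)=C/CC/C(C)=C/CS(=O)(=O)c1ccc(C)cc1 | intermediate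
31 | O,C-dilithio derivative of 30 (lithium alkoxide and α-sulfonyl carbanion, not isolated) | CC(C)=CCC/C(C)=C/CC[C@](C)(O[Li])C#CC/C(C)=C/CC/C(C)=C/C([Li])S(=O)(=O)c1ccc(C)cc1 | intermediate
32 | {[(2R)-2-[(3E,7E,11E,15E,19E,24S,27E)-24-hydroxy-4,8,12,16,20,24,28,32-octamethyl-2,14-bis(4-methylbenzenesulfonyl)tritriaconta-3,7,11,15,19,27,31-heptaen-22-yn-1-yl]-2,7,8-trimethyl-3,4-dihydro-2H-chromen-6-yl]oxy}tri(propan-2-yl)silane, diastereomers at C2' and C14' | CC(C)=CCC/C(C)=C/CC[C@](C)(O)C#CC/C(C)=C/CC/C(C)=C/C(S(=O)(=O)c1ccc(C)cc1)C/C(C)=C/CC/C(C)=C/CC/C(C)=C/C(C[C@@]2(C)CCc3cc(O[Si](C(C)C)(C(C)C)C(C)C)c(C)c(C)c3O2)S(=O)(=O)c4ccc(C)cc4 | intermediate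
33 | {[(2S)-2-[(3E,7E,11E,15E,19E,24S,27E)-24-hydroxy-4,8,12,16,20,24,28,32-octamethyltritriaconta-3,7,11,15,19,27,31-heptaen-22-yn-1-yl]-2,7,8-trimethyl-3,4-dihydro-2H-chromen-6-yl]oxy}tri(propan-2-yl)silane | CC(C)=CCC/C(C)=C/CC[C@](C)(O)C#CC/C(C)=C/CC/C(C)=C/CC/C(C)=C/CC/C(C)=C/CC/C(C)=C/CC[C@@]1(C)CCc2cc(O[Si](C(C)C)(C(C)C)C(C)C)c(C)c(C)c2O1 | intermediate
34 | {[(2S)-2-[(3E,7E,11E,15E,19E,22E,24S,27E)-24-hydroxy-4,8,12,16,20,24,28,32-octamethyltritriaconta-3,7,11,15,19,22,27,31-octaen-1-yl]-2,7,8-trimethyl-3,4-dihydro-2H-chromen-6-yl]oxy}tri(propan-2-yl)silane | CC(C)=CCC/C(C)=C/CC[C@](C)(O)/C=C/C/C(C)=C/CC/C(C)=C/CC/C(C)=C/CC/C(C)=C/CC/C(C)=C/CC[C@@]1(C)CCc2cc(O[Si](C(C)C)(C(C)C)C(C)C)c(C)c(C)c2O1 | intermediate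
35 | (2S)-2-[(3E,7E,11E,15E,19E,22E,24S,27E)-24-hydroxy-4,8,12,16,20,24,28,32-octamethyltritriaconta-3,7,11,15,19,22,27,31-octaen-1-yl]-2,7,8-trimethyl-3,4-dihydro-2H-chromen-6-ol | CC(C)=CCC/C(C)=C/CC[C@](C)(O)/C=C/C/C(C)=C/CC/C(C)=C/CC/C(C)=C/CC/C(C)=C/CC/C(C)=C/CC[C@@]1(C)CCc2cc(O)c(C)c(C)c2O1 | target

Total step count: 24 steps.
Longest linear sequence: 15 steps (steps 1–5, 7–9, 11–13, 21–24).

Steps most likely to fail

Step 7. The palladium-catalysed ring closure may stall, because oxidative addition into the electron-rich aryl bromide flanked by two ortho groups is slow and the magnesium and copper salts of the first stage can interfere. A second hazard is Lewis-acid rearrangement of the epoxide before the Grignard reagent attacks. The fallback sets out from 7 and 9 and comes back at 12; it makes the two bonds in separate operations and the ether bond by a redox route instead of a cross-coupling. The Grignard opening is run alone and worked up to give the bromo alcohol (2R)-1-(benzyloxy)-4-{2-bromo-3,4-dimethyl-5-[tri(propan-2-yl)silyloxy]phenyl}-2-methylbutan-2-ol F1. Bu4NF removes the silyl group to give 4-bromo-5-[(3R)-4-(benzyloxy)-3-hydroxy-3-methylbutyl]-2,3-dimethylphenol F2. Teuber oxidation with K2NO(SO3)2, with loss of the para bromide, should give the quinone 2-[(3R)-4-(benzyloxy)-3-hydroxy-3-methylbutyl]-5,6-dimethylcyclohexa-2,5-diene-1,4-dione F3. Reductive cyclisation (Zn, AcOH, HCl) through the cyclic hemiketal at C8a keeps the C2–O bond and therefore the configuration, and should give (2R)-2-[(benzyloxy)methyl]-2,7,8-trimethyl-3,4-dihydro-2H-chromen-6-ol F4. TIPSCl and imidazole then return 12.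

Step 12. On this advanced intermediate the allylic oxidation may run on to the enal or attack the internal alkenes, so conversion may have to be kept low. The fallback sets out from 16 and comes back at 19; it puts the oxygen in before the coupling. SeO2/t-BuOOH oxidation of 16 gives (2E,6E,10E)-2,6,10-trimethyl-12-(4-methylbenzenesulfonyl)dodeca-2,6,10-trien-1-ol F5. Dihydropyran with pyridinium 4-toluenesulfonate gives the tetrahydropyranyl ether 2-{[(2E,6E,10E)-2,6,10-trimethyl-12-(4-methylbenzenesulfonyl)dodeca-2,6,10-trien-1-yl]oxy}oxane F6. Its lithio derivative is alkylated with triflate 14 as in step 11 to give 2-{[(2E,6E,10E)-2,6,10-trimethyl-12-(4-methylbenzenesulfonyl)-13-[(2R)-2,7,8-trimethyl-6-{[tri(propan-2-yl)silyl]oxy}-3,4-dihydro-2H-chromen-2-yl]trideca-2,6,10-trien-1-yl]oxy}oxane F7. Methanolysis with pyridinium 4-toluenesulfonate returns 19.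

Step 22. Palladium hydride species may partly reduce the alkyne, and the alkenes may migrate or lose geometry during π-allyl formation. The fallback sets out from 25 and comes back at 34; it makes the E alkene before any hydride step. Palladium-catalysed hydrostannation of 25 (Bu3SnH, PdCl2(PPh3)2) gives the vinylstannane (1E,3S,6E)-3,7,11-trimethyl-1-(tributylstannyl)dodeca-1,6,10-trien-3-ol F8. Stille coupling with allylic bromide 29 (Pd2(dba)3, AsPh3) gives (2E,6E,9E,11S,14E)-3,7,11,15,19-pentamethyl-1-(4-methylbenzenesulfonyl)icosa-2,6,9,14,18-pentaen-11-ol F9. Its dianion is alkylated with 20 as in step 21 to give {[(2R)-2-[(3E,7E,11E,15E,19E,22E,24S,27E)-24-hydroxy-4,8,12,16,20,24,28,32-octamethyl-2,14-bis(4-methylbenzenesulfonyl)tritriaconta-3,7,11,15,19,22,27,31-octaen-1-yl]-2,7,8-trimethyl-3,4-dihydro-2H-chromen-6-yl]oxy}tri(propan-2-yl)silane F10. The desulfonylation conditions of step 22 then give 34 directly, and step 23 is not needed.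

Further compounds

F1 | step 7 | (2R)-1-(benzyloxy)-4-{2-bromo-3,4-dimethyl-5-[tri(propan-2-yl)silyloxy]phenyl}-2-methylbutan-2-ol | c1ccccc1COC[C@@](O)(C)CCc2cc(O[Si](C(C)C)(C(C)C)C(C)C)c(C)c(C)c2Br
F2 | step 7 | 4-bromo-5-[(3R)-4-(benzyloxy)-3-hydroxy-3-methylbutyl]-2,3-dimethylphenol | c1ccccc1COC[C@@](O)(C)CCc2cc(O)c(C)c(C)c2Br
F3 | step 7 | 2-[(3R)-4-(benzyloxy)-3-hydroxy-3-methylbutyl]-5,6-dimethylcyclohexa-2,5-diene-1,4-dione | c1ccccc1COC[C@@](O)(C)CCC2=CC(=O)C(C)=C(C)C2=O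
F4 | step 7 | (2R)-2-[(benzyloxy)methyl]-2,7,8-trimethyl-3,4-dihydro-2H-chromen-6-ol | c1ccccc1COC[C@@]2(C)CCc3cc(O)c(C)c(C)c3O2
F5 | step 12 | (2E,6E,10E)-2,6,10-trimethyl-12-(4-methylbenzenesulfonyl)dodeca-2,6,10-trien-1-ol | OC/C(C)=C/CC/C(C)=C/CC/C(C)=C/CS(=O)(=O)c1ccc(C)cc1
F6 | step 12 | 2-{[(2E,6E,10E)-2,6,10-trimethyl-12-(4-methylbenzenesulfonyl)dodeca-2,6,10-trien-1-yl]oxy}oxane | O(C1CCCCO1)C/C(C)=C/CC/C(C)=C/CC/C(C)=C/CS(=O)(=O)c2ccc(C)cc2
F7 | step 12 | 2-{[(2E,6E,10E)-2,6,10-trimethyl-12-(4-methylbenzenesulfonyl)-13-[(2R)-2,7,8-trimethyl-6-{[tri(propan-2-yl)silyl]oxy}-3,4-dihydro-2H-chromen-2-yl]trideca-2,6,10-trien-1-yl]oxy}oxane | O(C1CCCCO1)C/C(C)=C/CC/C(C)=C/CC/C(C)=C/C(C[C@@]2(C)CCc3cc(O[Si](C(C)C)(C(C)C)C(C)C)c(C)c(C)c3O2)S(=O)(=O)c4ccc(C)cc4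
F8 | step 22 | (1E,3S,6E)-3,7,11-trimethyl-1-(tributylstannyl)dodeca-1,6,10-trien-3-ol | CC(C)=CCC/C(C)=C/CC[C@](C)(O)/C=C/[Sn](CCCC)(CCCC)CCCC
F9 | step 22 | (2E,6E,9E,11S,14E)-3,7,11,15,19-pentamethyl-1-(4-methylbenzenesulfonyl)icosa-2,6,9,14,18-pentaen-11-ol | CC(C)=CCC/C(C)=C/CC[C@](C)(O)/C=C/C/C(C)=C/CC/C(C)=C/CS(=O)(=O)c1ccc(C)cc1
F10 | step 22 | {[(2R)-2-[(3E,7E,11E,15E,19E,22E,24S,27E)-24-hydroxy-4,8,12,16,20,24,28,32-octamethyl-2,14-bis(4-methylbenzenesulfonyl)tritriaconta-3,7,11,15,19,22,27,31-octaen-1-yl]-2,7,8-trimethyl-3,4-dihydro-2H-chromen-6-yl]oxy}tri(propan-2-yl)silane | CC(C)=CCC/C(C)=C/CC[C@](C)(O)/C=C/C/C(C)=C/CC/C(C)=C/C(S(=O)(=O)c1ccc(C)cc1)C/C(C)=C/CC/C(C)=C/CC/C(C)=C/C(C[C@@]2(C)CCc3cc(O[Si](C(C)C)(C(C)C)C(C)C)c(C)c(C)c3O2)S(=O)(=O)c4ccc(C)cc4
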